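**Retrosynthetic overview**
- Fischerin ⇒ removal of two O‑allyl groups and one O‑SiEt3 from a protected ketone; the C3–acyl bond comes from a C3‑magnesiated N‑allyloxy‑pyridone plus a decalin aldehyde, then oxidation.
- Decalin aldehyde ⇐ methyl ester ⇐ key step: catalyst‑controlled intramolecular Diels–Alder reaction of an acyclic (2Z,8E,10E)‑trienoate. Both carbocycles and all four stereocentres arise from an achiral chain (Z‑dienophile gives the cis ring fusion; C1 is then epimerised). Trienoate ⇐ dienal ⇐ sorbyl acetate + C4 Grignard reagent.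
- Epoxy‑diol ring ⇐ hydroxyl‑directed epoxidation ⇐ CBS reduction ⇐ CuH desymmetrisation of a prochiral p‑quinol silyl ether ⇐ 5‑lithiopyridone + benzoquinone monoketal.
- N‑Allyloxy‑pyridone ⇐ 5‑bromo‑2,4‑dichloropyridine (N‑oxidation, double SNAr, O→O allyl shift).
- Ring order: pyridine ring bought; decalin rings A and B together (step 3); cyclohexane ring attached (step 7); epoxide closed last (step 10).

Assumption: for the two catalyst‑controlled steps on new substrates (steps 3 and 8) the catalyst hand written is the one expected from the accepted models; if the sense proves opposite, the mirror‑image catalyst (equally available) is used and nothing else changes.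

**Route**

Step 1
Reactants: 1 (2E,4E)-hexa-2,4-dien-1-yl acetate; 2 2-(3-chloropropyl)-1,3-dioxolane
Product: 5 (6E,8E)-deca-6,8-dienal, via Grignard reagent 3 (not isolated), via dienyl dioxolane 4 (not isolated)
Conditions: 2, Mg, THF, 50 °C; then 1, Li2CuCl4 (3 mol %), THF, −20 → 0 °C; then 2 M HCl, THF, rt
Reagents that add atoms: water, O
Why: Kochi-type copper-catalysed coupling of an alkyl Grignard reagent with a primary dienyl acetate occurs at the α-carbon and keeps the conjugated E,E-diene (the pheromone-type sorbyl coupling), and dilute acid then hydrolyses the dioxolane; no stereocentre is formed.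

Step 2
Reactants: 5 (6E,8E)-deca-6,8-dienal; 6 methyl 2-[bis(2,2,2-trifluoroethoxy)phosphoryl]acetate
Product: 7 methyl (2Z,8E,10E)-dodeca-2,8,10-trienoate
Conditions: 6, KHMDS, 18-crown-6, THF, −78 °C; then 5, −78 °C
Reagents that add atoms: none
Why: Still–Gennari Horner–Wadsworth–Emmons olefination, in which the electron-poor phosphonate collapses under kinetic control to the Z-enoate (typically >15:1 for unbranched aldehydes).

Step 3
Reactants: 7 methyl (2Z,8E,10E)-dodeca-2,8,10-trienoate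
Product: 9 methyl (1R,2S,4aR,8aR)-2-methyl-1,2,4a,5,6,7,8,8a-octahydronaphthalene-1-carboxylate, via all-cis cycloadduct 8 (not isolated)
Conditions: (S)-B-o-tolyl-oxazaborolidine/Tf2NH (20 mol %), CH2Cl2, −20 → 0 °C; then NaOMe, MeOH, 50 °C
Reagents that add atoms: none
Why: Proposed new method: a chiral oxazaborolidinium-catalysed intramolecular Diels–Alder reaction of a (Z)-enoate (closest known chemistry: the same cationic oxazaborolidines in intermolecular Diels–Alder reactions of acrylate and crotonate esters and in intramolecular reactions of (E)-trienals, and thermal or Lewis-acid cyclisations of (Z)-trienoates to cis-fused adducts); the ester binds boron anti to OMe in its s-trans form so the Z-β-CH2 points away from the catalyst, the activated ester sits endo and, being cis to the tether, holds the tether endo as well, so the (E,E)-diene adds to the unshielded face to give the cis-fused all-cis adduct 8 (C2, C4a and C8a set here, both rings formed at once), the non-nucleophilic Tf2N⁻ counter-ion offers no addition–elimination path for Z→E isomerisation, and NaOMe then epimerises the axial ester at C1 to the equatorial one, trans to both neighbours, which is the thermodynamic and natural configuration.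

Step 4
Reactants: 9 methyl (1R,2S,4aR,8aR)-2-methyl-1,2,4a,5,6,7,8,8a-octahydronaphthalene-1-carboxylate
Product: 10 (1R,2S,4aR,8aR)-2-methyl-1,2,4a,5,6,7,8,8a-octahydronaphthalene-1-carbaldehyde
Conditions: DIBAL-H (1.1 equiv), CH2Cl2, −78 °C; MeOH, then Rochelle salt
Reagents that add atoms: none
Why: Partial hydride reduction of a hindered ester stops at the aluminium hemiacetal at −78 °C and releases the aldehyde on work-up, and C1 is already in its thermodynamic configuration so it is not at risk.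

Step 5
Reactants: 11 5-bromo-2,4-dichloropyridine
Product: 12 5-bromo-2,4-dichloropyridine 1-oxide
Conditions: urea·H2O2, (CF3CO)2O, CH2Cl2, 0 °C → rt
Reagents that add atoms: urea–hydrogen peroxide, OO.NC(N)=O
Why: Trifluoroperacetic acid generated in situ is the standard reagent for N-oxidation of electron-poor halopyridines.

Step 6
Reactants: 12 5-bromo-2,4-dichloropyridine 1-oxide
Product: 14 5-bromo-1,4-bis(prop-2-en-1-yloxy)pyridin-2(1H)-one, via bis(allyloxy)pyridine N-oxide 13 (not isolated)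
Conditions: allyl alcohol (2.5 equiv), NaH, THF, 0 °C → rt; then PhMe, 100 °C
Reagents that add atoms: prop-2-en-1-ol, C=CCO
Why: The N-oxide activates both the 2- and 4-chlorides for SNAr by allyloxide (the 5-bromide is inert), and heating then triggers the known thermal rearrangement of 2-alkoxypyridine N-oxides to 1-alkoxy-2-pyridones (O→O allyl shift), driven by formation of the pyridone carbonyl.

Step 7
Reactants: 14 5-bromo-1,4-bis(prop-2-en-1-yloxy)pyridin-2(1H)-one; 15 4,4-dimethoxycyclohexa-2,5-dien-1-one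
Product: 18 1,4-bis(prop-2-en-1-yloxy)-5-[4-oxo-1-(triethylsilyloxy)cyclohexa-2,5-dien-1-yl]pyridin-2(1H)-one, via 5-lithiopyridone 16 (not isolated), via quinol ketal silyl ether 17 (not isolated)
Conditions: t-BuLi (2.1 equiv), THF, −78 °C; 15, −78 °C; TESOTf, −78 → 0 °C; then 1 M aq. oxalic acid, THF, rt
Reagents that add atoms: triethylsilyl trifluoromethanesulfonate, CC[Si](CC)(CC)OS(=O)(=O)C(F)(F)F; water, O
Why: Bromine–lithium exchange is faster than any attack on the allyl ethers at −78 °C, aryllithiums add 1,2 to quinone monoketals, the tertiary alkoxide is silylated in situ and the dimethyl ketal hydrolyses under mild acid that leaves the tertiary silyl ether; the product is achiral (prochiral quaternary carbon).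

Step 8
Reactants: 18 1,4-bis(prop-2-en-1-yloxy)-5-[4-oxo-1-(triethylsilyloxy)cyclohexa-2,5-dien-1-yl]pyridin-2(1H)-one
Product: 20 1,4-bis(prop-2-en-1-yloxy)-5-[(1R)-4-oxo-1-(triethylsilyloxy)cyclohex-2-en-1-yl]pyridin-2(1H)-one, via silyl dienol ether 19 (not isolated)
Conditions: Cu(OAc)2 (5 mol %), (R,R)-Ph-BPE (6 mol %), (EtO)2MeSiH (1.2 equiv), PhMe, −30 °C; then 1 M aq. HCl, THF, 0 °C
Reagents that add atoms: none
Why: CuH-catalysed asymmetric conjugate reduction desymmetrises the 4,4-disubstituted cyclohexadienone (known reaction type), the chiral ligand choosing one of the two enantiotopic enone arms and thereby fixing the quaternary carbinol centre, while trapping of the copper enolate as silyl dienol ether 19 protects the product from over-reduction.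

Step 9
Reactants: 20 1,4-bis(prop-2-en-1-yloxy)-5-[(1R)-4-oxo-1-(triethylsilyloxy)cyclohex-2-en-1-yl]pyridin-2(1H)-one
Product: 21 1,4-bis(prop-2-en-1-yloxy)-5-[(1R,4R)-4-hydroxy-1-(triethylsilyloxy)cyclohex-2-en-1-yl]pyridin-2(1H)-one
Conditions: (S)-Me-CBS (20 mol %), catecholborane (1.5 equiv), PhMe, −78 °C
Reagents that add atoms: none
Why: Corey–Bakshi–Shibata 1,2-reduction under reagent control (alkenyl arm as the large group) gives the (4R)-allylic alcohol, trans to the silyloxy group, and catecholborane at −78 °C does not hydroborate the allyl ethers.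

Step 10
Reactants: 21 1,4-bis(prop-2-en-1-yloxy)-5-[(1R,4R)-4-hydroxy-1-(triethylsilyloxy)cyclohex-2-en-1-yl]pyridin-2(1H)-one
Product: 22 1,4-bis(prop-2-en-1-yloxy)-5-[(1R,2S,5R,6R)-5-hydroxy-2-(triethylsilyloxy)-7-oxabicyclo[4.1.0]heptan-2-yl]pyridin-2(1H)-one
Conditions: VO(acac)2 (5 mol %), t-BuOOH (decane), CH2Cl2, 0 °C → rt
Reagents that add atoms: tert-butyl hydroperoxide, CC(C)(C)OO
Why: Vanadium-catalysed hydroxyl-directed epoxidation delivers oxygen syn to the free secondary allylic alcohol, which is also the face anti to the bulky tertiary silyl ether (it cannot bind vanadium), so the epoxide is cis to the secondary OH and trans to the tertiary oxygen; the allyl ethers are not allylic alcohols and stay untouched.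

Step 11
Reactants: 22 1,4-bis(prop-2-en-1-yloxy)-5-[(1R,2S,5R,6R)-5-hydroxy-2-(triethylsilyloxy)-7-oxabicyclo[4.1.0]heptan-2-yl]pyridin-2(1H)-one; 10 (1R,2S,4aR,8aR)-2-methyl-1,2,4a,5,6,7,8,8a-octahydronaphthalene-1-carbaldehyde
Product: 24 3-{hydroxy[(1R,2S,4aR,8aR)-2-methyl-1,2,4a,5,6,7,8,8a-octahydronaphthalen-1-yl]methyl}-1,4-bis(prop-2-en-1-yloxy)-5-[(1R,2S,5R,6R)-5-hydroxy-2-(triethylsilyloxy)-7-oxabicyclo[4.1.0]heptan-2-yl]pyridin-2(1H)-one (both carbinol epimers), via C3-magnesiated pyridone 23 (not isolated)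
Conditions: TMPMgCl·LiCl (2.2 equiv), THF, −20 → 0 °C; then 10, −20 °C → rt
Reagents that add atoms: none
Why: Directed deprotonative magnesiation with the Knochel–Hauser base (first equivalent forms the alkoxide) occurs at C3, flanked by the C2 carbonyl and the 4-alkoxy group as in the known C3-metalation of 4-alkoxy-2-pyridones, and the aryl-magnesium adds 1,2 to the aldehyde; the new carbinol centre is not controlled and is removed in step 12.

Step 12
Reactants: 24 the carbinol from step 11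
Product: 25 3-[(1R,2S,4aR,8aR)-2-methyl-1,2,4a,5,6,7,8,8a-octahydronaphthalene-1-carbonyl]-1,4-bis(prop-2-en-1-yloxy)-5-[(1R,2S,5R,6R)-5-hydroxy-2-(triethylsilyloxy)-7-oxabicyclo[4.1.0]heptan-2-yl]pyridin-2(1H)-one
Conditions: MnO2 (activated, excess), CH2Cl2, rt
Reagents that add atoms: none
Why: MnO2 oxidises only the activated carbinol (attached to the pyridone C3=C4 enol-ether unit) and leaves the unactivated secondary epoxy alcohol, and C1 next to the new ketone remains in its thermodynamic configuration.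

Step 13
Reactants: 25 the ketone from step 12
Product: 26 5-[(1R,2S,5R,6R)-2,5-dihydroxy-7-oxabicyclo[4.1.0]heptan-2-yl]-3-[(1R,2S,4aR,8aR)-2-methyl-1,2,4a,5,6,7,8,8a-octahydronaphthalene-1-carbonyl]-1,4-bis(prop-2-en-1-yloxy)pyridin-2(1H)-one
Conditions: Et3N·3HF, MeCN, rt
Reagents that add atoms: none
Why: Fluoride-mediated desilylation with a mild, nearly neutral HF source removes the tertiary silyl ether while the pyridone is still O-allylated and acylated, so the tertiary carbinol is not prone to ionisation and the epoxide is not opened.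

Step 14
Reactants: 26 the bis-allyl ether from step 13
Product: 27 fischerin, 1,4-dihydroxy-5-[(1R,2S,5R,6R)-2,5-dihydroxy-7-oxabicyclo[4.1.0]heptan-2-yl]-3-[(1R,2S,4aR,8aR)-2-methyl-1,2,4a,5,6,7,8,8a-octahydronaphthalene-1-carbonyl]pyridin-2(1H)-one
Conditions: Pd(PPh3)4 (5 mol %), morpholine (10 equiv), THF, rt
Reagents that add atoms: none
Why: Tsuji–Trost-type Pd(0) deallylation cleaves both the hydroxamate-type N–O-allyl and the vinylogous-ester O-allyl groups under neutral conditions with morpholine as allyl acceptor, leaving the epoxide, the tertiary carbinol and the ring alkene untouched.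

**Compound list**
1 | (2E,4E)-hexa-2,4-dien-1-yl acetate | C/C=C/C=C/COC(C)=O | starting material
2 | 2-(3-chloropropyl)-1,3-dioxolane | ClCCCC1OCCO1 | starting material
3 | [3-(1,3-dioxolan-2-yl)propyl]magnesium chloride | Cl[Mg]CCCC1OCCO1 | intermediate
4 | 2-[(5E,7E)-nona-5,7-dien-1-yl]-1,3-dioxolane | C/C=C/C=C/CCCCC1OCCO1 | intermediate
5 | (6E,8E)-deca-6,8-dienal | C/C=C/C=C/CCCCC=O | intermediate
6 | methyl 2-[bis(2,2,2-trifluoroethoxy)phosphoryl]acetate | COC(=O)CP(=O)(OCC(F)(F)F)OCC(F)(F)F | starting material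
7 | methyl (2Z,8E,10E)-dodeca-2,8,10-trienoate | C/C=C/C=C/CCCC/C=C\C(=O)OC | intermediate
8 | methyl (1S,2S,4aR,8aR)-2-methyl-1,2,4a,5,6,7,8,8a-octahydronaphthalene-1-carboxylate (H-1, H-2, H-4a, H-8a all cis) | C[C@H]1C=C[C@H]2CCCC[C@H]2[C@H]1C(=O)OC | intermediate
9 | methyl (1R,2S,4aR,8aR)-2-methyl-1,2,4a,5,6,7,8,8a-octahydronaphthalene-1-carboxylate | C[C@H]1C=C[C@H]2CCCC[C@H]2[C@@H]1C(=O)OC | intermediate
10 | (1R,2S,4aR,8aR)-2-methyl-1,2,4a,5,6,7,8,8a-octahydronaphthalene-1-carbaldehyde | C[C@H]1C=C[C@H]2CCCC[C@H]2[C@@H]1C=O | intermediate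
11 | 5-bromo-2,4-dichloropyridine | Clc1cc(Cl)c(Br)cn1 | starting material
12 | 5-bromo-2,4-dichloropyridine 1-oxide | [O-][n+]1cc(Br)c(Cl)cc1Cl | intermediate
13 | 5-bromo-2,4-bis(prop-2-en-1-yloxy)pyridine 1-oxide | [O-][n+]1cc(Br)c(OCC=C)cc1OCC=C | intermediate
14 | 5-bromo-1,4-bis(prop-2-en-1-yloxy)pyridin-2(1H)-one | C=CCOn1cc(Br)c(OCC=C)cc1=O | intermediate
15 | 4,4-dimethoxycyclohexa-2,5-dien-1-one | COC1(OC)C=CC(=O)C=C1 | starting material
16 | 5-lithio-1,4-bis(prop-2-en-1-yloxy)pyridin-2(1H)-one | [Li]c1cn(OCC=C)c(=O)cc1OCC=C | intermediate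
17 | 5-[4,4-dimethoxy-1-(triethylsilyloxy)cyclohexa-2,5-dien-1-yl]-1,4-bis(prop-2-en-1-yloxy)pyridin-2(1H)-one | C=CCOn1cc(C2(O[Si](CC)(CC)CC)C=CC(OC)(OC)C=C2)c(OCC=C)cc1=O | intermediate
18 | 1,4-bis(prop-2-en-1-yloxy)-5-[4-oxo-1-(triethylsilyloxy)cyclohexa-2,5-dien-1-yl]pyridin-2(1H)-one | C=CCOn1cc(C2(O[Si](CC)(CC)CC)C=CC(=O)C=C2)c(OCC=C)cc1=O | intermediate
19 | 5-[(1R)-4-[diethoxy(methyl)silyloxy]-1-(triethylsilyloxy)cyclohexa-2,4-dien-1-yl]-1,4-bis(prop-2-en-1-yloxy)pyridin-2(1H)-one | C=CCOn1cc([C@@]2(O[Si](CC)(CC)CC)CC=C(O[Si](C)(OCC)OCC)C=C2)c(OCC=C)cc1=O | intermediate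
20 | 1,4-bis(prop-2-en-1-yloxy)-5-[(1R)-4-oxo-1-(triethylsilyloxy)cyclohex-2-en-1-yl]pyridin-2(1H)-one | C=CCOn1cc([C@@]2(O[Si](CC)(CC)CC)CCC(=O)C=C2)c(OCC=C)cc1=O | intermediate
21 | 1,4-bis(prop-2-en-1-yloxy)-5-[(1R,4R)-4-hydroxy-1-(triethylsilyloxy)cyclohex-2-en-1-yl]pyridin-2(1H)-one (OH trans to OSiEt3) | C=CCOn1cc([C@@]2(O[Si](CC)(CC)CC)CC[C@@H](O)C=C2)c(OCC=C)cc1=O | intermediate
22 | 1,4-bis(prop-2-en-1-yloxy)-5-[(1R,2S,5R,6R)-5-hydroxy-2-(triethylsilyloxy)-7-oxabicyclo[4.1.0]heptan-2-yl]pyridin-2(1H)-one | C=CCOn1cc([C@@]2(O[Si](CC)(CC)CC)CC[C@@H](O)[C@H]3O[C@H]32)c(OCC=C)cc1=O | intermediate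
23 | 3-(chloromagnesio) derivative of 22 as its chloromagnesium alkoxide | C=CCOn1cc([C@@]2(O[Si](CC)(CC)CC)CC[C@@H](O[Mg]Cl)[C@H]3O[C@H]32)c(OCC=C)c([Mg]Cl)c1=O | intermediate
24 | 3-{hydroxy[(1R,2S,4aR,8aR)-2-methyl-1,2,4a,5,6,7,8,8a-octahydronaphthalen-1-yl]methyl} derivative of 22 (carbinol epimers) | C[C@H]1C=C[C@H]2CCCC[C@H]2[C@@H]1C(O)c1c(OCC=C)c([C@@]2(O[Si](CC)(CC)CC)CC[C@@H](O)[C@H]3O[C@H]32)cn(OCC=C)c1=O | intermediate
25 | 3-[(1R,2S,4aR,8aR)-2-methyl-1,2,4a,5,6,7,8,8a-octahydronaphthalene-1-carbonyl] derivative of 22 | C[C@H]1C=C[C@H]2CCCC[C@H]2[C@@H]1C(=O)c1c(OCC=C)c([C@@]2(O[Si](CC)(CC)CC)CC[C@@H](O)[C@H]3O[C@H]32)cn(OCC=C)c1=O | intermediate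
26 | 5-[(1R,2S,5R,6R)-2,5-dihydroxy-7-oxabicyclo[4.1.0]heptan-2-yl]-3-[(1R,2S,4aR,8aR)-2-methyl-1,2,4a,5,6,7,8,8a-octahydronaphthalene-1-carbonyl]-1,4-bis(prop-2-en-1-yloxy)pyridin-2(1H)-one | C[C@H]1C=C[C@H]2CCCC[C@H]2[C@@H]1C(=O)c1c(OCC=C)c([C@@]2(O)CC[C@@H](O)[C@H]3O[C@H]32)cn(OCC=C)c1=O | intermediate
27 | fischerin | C[C@H]1C=C[C@H]2CCCC[C@H]2[C@@H]1C(=O)c1c(O)c([C@@]2(O)CC[C@@H](O)[C@H]3O[C@H]32)cn(O)c1=O | target

**Step count**
Total: 14 steps. Longest linear sequence: 10 steps (steps 5–14, from 5-bromo-2,4-dichloropyridine); the decalin branch (steps 1–4) joins at step 11.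

**Steps most likely to fail, with fallbacks**

Step 3 (enantioselective Z-triene cycloaddition). The risks are low ee with a Z-enoate and Z→E leakage giving trans-fused material. The fallback sets out from 7 and comes back at 9. Compound 7 is cyclised thermally with no chiral control (PhMe, BHT, 180 °C, sealed tube), which gives 8 together with its mirror image, methyl (1R,2R,4aS,8aS)-2-methyl-1,2,4a,5,6,7,8,8a-octahydronaphthalene-1-carboxylate F1. NaOMe/MeOH then gives 9 together with its enantiomer, methyl (1S,2R,4aS,8aS)-2-methyl-1,2,4a,5,6,7,8,8a-octahydronaphthalene-1-carboxylate F2. Saponification (LiOH, THF–MeOH–H2O) gives (1R,2S,4aR,8aR)-2-methyl-1,2,4a,5,6,7,8,8a-octahydronaphthalene-1-carboxylic acid F3 and its enantiomer, the (1S,2R,4aS,8aS)-acid F4. Classical resolution follows by crystallising the (R)-1-phenylethylammonium salt of the wanted acid F5 (the other hand of the amine is used if the salt of F4 is the less soluble one). Liberation with aqueous HCl and re-esterification (TMSCHN2, MeOH–PhMe) return enantiopure 9, and the route continues with step 4.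

Step 8 (CuH desymmetrisation). The risks are modest ee on an aryl/silyloxy-substituted dienone and over-reduction. The fallback sets out from 14 and comes back at 20. Bromine–lithium exchange as in step 7 (via 16) is followed by addition to the known enone (S)-4-(triethylsilyloxy)cyclohex-2-en-1-one F6, where the nucleophile enters anti to the 4-silyloxy group. In situ silylation (TESOTf) gives 5-[(1R,4S)-1,4-bis(triethylsilyloxy)cyclohex-2-en-1-yl]-1,4-bis(prop-2-en-1-yloxy)pyridin-2(1H)-one F7. Selective methanolysis of the less hindered secondary allylic silyl ether (PPTS, MeOH, 0 °C) gives 5-[(1R,4S)-4-hydroxy-1-(triethylsilyloxy)cyclohex-2-en-1-yl]-1,4-bis(prop-2-en-1-yloxy)pyridin-2(1H)-one F8. Allylic oxidation (MnO2, CH2Cl2) then gives 20, and the route continues with step 9. Here the quaternary carbinol centre is set by substrate control from a bought stereocentre that is then destroyed.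

Step 11 (C3 magnesiation and addition). The risks are slow or unselective deprotonation (C6–H or the N–O–CH2 group) and enolisation of the hindered aldehyde. The fallback sets out from 22 and comes back at 23. The electron-rich C3 position is iodinated (NIS, MeCN, 0 °C) to give the 3-iodo derivative of 22 F9. Iodine–magnesium exchange (i-PrMgCl·LiCl, 2.1 equiv, THF, −40 °C) generates the same magnesium species 23, to which 10 is added as in step 11.

**Further compounds**
F1 | step 3 | methyl (1R,2R,4aS,8aS)-2-methyl-1,2,4a,5,6,7,8,8a-octahydronaphthalene-1-carboxylate (mirror image of 8) | C[C@@H]1C=C[C@@H]2CCCC[C@@H]2[C@@H]1C(=O)OC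
F2 | step 3 | methyl (1S,2R,4aS,8aS)-2-methyl-1,2,4a,5,6,7,8,8a-octahydronaphthalene-1-carboxylate (mirror image of 9) | C[C@@H]1C=C[C@@H]2CCCC[C@@H]2[C@H]1C(=O)OC
F3 | step 3 | (1R,2S,4aR,8aR)-2-methyl-1,2,4a,5,6,7,8,8a-octahydronaphthalene-1-carboxylic acid | C[C@H]1C=C[C@H]2CCCC[C@H]2[C@@H]1C(=O)O
F4 | step 3 | (1S,2R,4aS,8aS)-2-methyl-1,2,4a,5,6,7,8,8a-octahydronaphthalene-1-carboxylic acid | C[C@@H]1C=C[C@@H]2CCCC[C@@H]2[C@H]1C(=O)O
F5 | step 3 | (R)-1-phenylethylammonium (1R,2S,4aR,8aR)-2-methyl-1,2,4a,5,6,7,8,8a-octahydronaphthalene-1-carboxylate | C[C@H]1C=C[C@H]2CCCC[C@H]2[C@@H]1C(=O)[O-].C[C@@H]([NH3+])c1ccccc1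
F6 | step 8 | (S)-4-(triethylsilyloxy)cyclohex-2-en-1-one | O=C1CC[C@H](O[Si](CC)(CC)CC)C=C1
F7 | step 8 | 5-[(1R,4S)-1,4-bis(triethylsilyloxy)cyclohex-2-en-1-yl]-1,4-bis(prop-2-en-1-yloxy)pyridin-2(1H)-one | C=CCOn1cc([C@@]2(O[Si](CC)(CC)CC)CC[C@H](O[Si](CC)(CC)CC)C=C2)c(OCC=C)cc1=O
F8 | step 8 | 5-[(1R,4S)-4-hydroxy-1-(triethylsilyloxy)cyclohex-2-en-1-yl]-1,4-bis(prop-2-en-1-yloxy)pyridin-2(1H)-one | C=CCOn1cc([C@@]2(O[Si](CC)(CC)CC)CC[C@H](O)C=C2)c(OCC=C)cc1=O
F9 | step 11 | 3-iodo-1,4-bis(prop-2-en-1-yloxy)-5-[(1R,2S,5R,6R)-5-hydroxy-2-(triethylsilyloxy)-7-oxabicyclo[4.1.0]heptan-2-yl]pyridin-2(1H)-one | C=CCOn1cc([C@@]2(O[Si](CC)(CC)CC)CC[C@@H](O)[C@H]3O[C@H]32)c(OCC=C)c(I)c1=O
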